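**Retrosynthetic overview**

1. Target 9 is traced back to the tert-butyl 4-oxochromane-3-carboxylate 7; the ester on C3 is a temporary activating group, lost at the end by acidolysis and decarboxylation.
2. Ring C of 7 is opened at the C2–C3 bond to the acyclic β-ketoester 5, an aryl 3,4-dimethoxybenzyl ether. In the forward sense this is an oxidative C–H/C–H coupling: DDQ removes hydride from the OCH2 group and a chiral copper enolate closes the ring.
3. Enabling feature: C2 is bonded to O1 and is benzylic to ring B, whose 4'-methoxy group is para to it. In 5 it is therefore the CH2 of a dimethoxybenzyl ether, the C–H bond that DDQ abstracts. C3 lies alpha to the C4 ketone and, with the temporary ester, chelates copper.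
4. 5 comes from C-acylation (Boc2O) of the acetophenone 3, and 3 from O-benzylation of commercial 2'-hydroxy-3',4',6'-trimethoxyacetophenone 1 with commercial 3,4-dimethoxybenzyl chloride 2.
5. Ring order: rings A and B are bought; ring C is the only ring formed, in step 3, together with the C2 stereocentre.

Key step: step 3

Assumption: the sense of induction of the copper bisoxazoline complex on this new substrate class cannot be predicted with certainty; the ligand enantiomer that gives the 2S series is to be identified by a first run.

**Route**

Step 1
Reactants: 1 1-(2-hydroxy-3,4,6-trimethoxyphenyl)ethanone; 2 4-(chloromethyl)-1,2-dimethoxybenzene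
Product: 3 1-{2-[(3,4-dimethoxybenzyl)oxy]-3,4,6-trimethoxyphenyl}ethanone
Conditions: K2CO3, n-Bu4NI (cat.), DMF, 60 °C
Reagents that add atoms: none
Why: Williamson ether synthesis, in which the phenoxide of 1 displaces chloride from the activated benzylic chloride by SN2 and no other nucleophilic site is present.

Step 2
Reactants: 3 1-{2-[(3,4-dimethoxybenzyl)oxy]-3,4,6-trimethoxyphenyl}ethanone
Product: 5 tert-butyl 3-{2-[(3,4-dimethoxybenzyl)oxy]-3,4,6-trimethoxyphenyl}-3-oxopropanoate, via lithium enolate 4 (not isolated)
Conditions: LiN(SiMe3)2 (2.1 equiv), THF, −78 °C; Boc2O, −78 to 0 °C; aq. NH4Cl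
Reagents that add atoms: di-tert-butyl dicarbonate (Boc2O), CC(C)(C)OC(=O)OC(=O)OC(C)(C)C
Why: C-acylation of a ketone lithium enolate (crossed Claisen-type condensation) at the only enolisable position, the acetyl CH3, with the second equivalent of base holding the product as its stabilised enolate so that double acylation is prevented.

Step 3
Reactants: 5 tert-butyl 3-{2-[(3,4-dimethoxybenzyl)oxy]-3,4,6-trimethoxyphenyl}-3-oxopropanoate
Product: 7 tert-butyl (2S,3R)-2-(3,4-dimethoxyphenyl)-5,7,8-trimethoxy-4-oxochromane-3-carboxylate, via oxocarbenium ion 6 (not isolated)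
Conditions: Cu(OTf)2 (10 mol %), t-Bu-BOX (12 mol %, enantiomer chosen for (2S,3R)-7), DDQ (1.1 equiv), 4 Å MS, CH2Cl2, −30 to 0 °C
Reagents that add atoms: none
Why: Proposed new method: DDQ takes hydride from the benzylic OCH2 of the 3,4-dimethoxybenzyl aryl ether 5 (charge-transfer complex, then C–H cleavage) and leaves the (E)-oxocarbenium ion 6, while Cu(OTf)2 and the bisoxazoline hold the β-ketoester as a chiral chelated enolate whose central carbon adds to the cationic carbon and so forms the C2–C3 bond. The closest known reaction types are the DDQ-mediated oxidative cyclisation of 4-methoxybenzyl and allyl alkyl ethers onto tethered enol acetates, which gives tetrahydropyran-4-ones, and its enantioselective form with tethered β-ketoesters under divalent copper bisoxazoline control; new here are the phenol-derived (aryl) ether as hydride donor and the benzo-fused ring. Ring C closes in a 6-(enolendo)-endo-trig mode, both the enolate C=C and the C=O+ bond lying inside the new ring, through a chair-like transition state with ring B pseudo-equatorial. C2 is controlled by the ligand: its tert-butyl groups shield one face of the square-planar copper enolate, the ortho tether can deliver the cation only to the open face, and the (E)-geometry of 6 turns this into one configuration at C2; C3 is set at the same time, equilibrates through the enol to trans and is erased in step 4. The step needs site selectivity for one C–H position, secured because only the ether CH2 gives a cation that is both bonded to O1 and conjugated with the 4-methoxy group of ring B, and it needs the copper-bound path to outrun cyclisation of the free enol, secured by the higher acidity of the chelated β-ketoester and the low temperature. A limit of 1.1 equiv of DDQ and dry conditions guard the product against further dehydrogenation and the cation against hydrolysis.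

Step 4
Reactants: 7 tert-butyl (2S,3R)-2-(3,4-dimethoxyphenyl)-5,7,8-trimethoxy-4-oxochromane-3-carboxylate
Product: 9 (2S)-2-(3,4-dimethoxyphenyl)-5,7,8-trimethoxychroman-4-one, via β-keto acid 8 (not isolated)
Conditions: TsOH·H2O (20 mol %), toluene, 80 °C
Reagents that add atoms: none
Why: Acid-promoted loss of isobutene from the tert-butyl ester followed by decarboxylation of the β-keto acid through its cyclic six-membered transition state (de-tert-butoxycarbonylation of a β-ketoester), which runs without base and thus without enolate-driven opening of ring C, so that C2 should stay untouched while C3 becomes CH2.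

**Compound list**

1 | 1-(2-hydroxy-3,4,6-trimethoxyphenyl)ethanone (2'-hydroxy-3',4',6'-trimethoxyacetophenone) | CC(=O)c1c(O)c(OC)c(OC)cc1OC | starting material
2 | 4-(chloromethyl)-1,2-dimethoxybenzene (3,4-dimethoxybenzyl chloride) | COc1ccc(CCl)cc1OC | starting material
3 | 1-{2-[(3,4-dimethoxybenzyl)oxy]-3,4,6-trimethoxyphenyl}ethanone | CC(=O)c1c(OCc2ccc(OC)c(OC)c2)c(OC)c(OC)cc1OC | intermediate
4 | lithium enolate of 3 (lithium 1-{2-[(3,4-dimethoxybenzyl)oxy]-3,4,6-trimethoxyphenyl}ethenolate) | [Li+].[O-]C(=C)c1c(OCc2ccc(OC)c(OC)c2)c(OC)c(OC)cc1OC | intermediate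
5 | tert-butyl 3-{2-[(3,4-dimethoxybenzyl)oxy]-3,4,6-trimethoxyphenyl}-3-oxopropanoate | CC(C)(C)OC(=O)CC(=O)c1c(OCc2ccc(OC)c(OC)c2)c(OC)c(OC)cc1OC | intermediate
6 | (E)-aryl(3,4-dimethoxybenzylidene)oxonium ion of 5, as ion pair with 2,3-dichloro-5,6-dicyano-4-hydroxyphenolate (β-ketoester unit bound to copper in the flask) | COc1ccc(/C=[O+]/c2c(OC)c(OC)cc(OC)c2C(=O)CC(=O)OC(C)(C)C)cc1OC.[O-]c1c(Cl)c(Cl)c(O)c(C#N)c1C#N | intermediate
7 | tert-butyl (2S,3R)-2-(3,4-dimethoxyphenyl)-5,7,8-trimethoxy-4-oxochromane-3-carboxylate (trans keto form, in equilibrium with its enol) | COc1ccc([C@@H]2[C@@H](C(=O)OC(C)(C)C)C(=O)c3c(OC)cc(OC)c(OC)c3O2)cc1OC | intermediate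
8 | (2S,3R)-2-(3,4-dimethoxyphenyl)-5,7,8-trimethoxy-4-oxochromane-3-carboxylic acid | COc1ccc([C@@H]2[C@@H](C(=O)O)C(=O)c3c(OC)cc(OC)c(OC)c3O2)cc1OC | intermediate
9 | (2S)-2-(3,4-dimethoxyphenyl)-5,7,8-trimethoxychroman-4-one ((2S)-5,7,8,3',4'-pentamethoxyflavanone) | COc1ccc([C@@H]2CC(=O)c3c(OC)cc(OC)c(OC)c3O2)cc1OC | target

**Step count**

Total steps: 4. Longest linear sequence: 4 steps (1 → 3 → 5 → 7 → 9).

**Steps most likely to fail**

Step 3 (Proposed new method). Facial control may be incomplete because the unbound enol cyclises in a racemic background reaction. The enol form of the product may be dehydrogenated further by DDQ to the chromone, with loss of C2. Traces of water may capture the cation and remove the benzyl group. The fallback uses known chemistry, sets out from 3 and comes back at 9. The lithium enolate 4 would be C-acylated with 2,2,2-trifluoroethyl trifluoroacetate to 4,4,4-trifluoro-1-{2-[(3,4-dimethoxybenzyl)oxy]-3,4,6-trimethoxyphenyl}butane-1,3-dione F1. Crude F1 would be treated with MsN3, Et3N and H2O in MeCN (detrifluoroacetylative diazo transfer) to give 2-diazo-1-{2-[(3,4-dimethoxybenzyl)oxy]-3,4,6-trimethoxyphenyl}ethanone F2. Rh2(BSP)4 (dirhodium tetrakis[N-(benzenesulfonyl)prolinate]; CH2Cl2, 40 °C) should then insert the carbenoid carbon into the same benzylic ether C–H bond. This 1,6-insertion is the known enantioselective route from 2-alkoxyaryl diazoketones to chroman-4-ones; it closes the same C2–C3 bond and gives 9 directly, so steps 2 and 4 fall away. The catalyst enantiomer is chosen as in the assumption above.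

Step 4. The configuration at C2 may erode during ester cleavage through acid-promoted reversible opening of ring C (retro-oxa-Michael or benzylic ionisation, both favoured by the 4'-methoxy group). The fallback sets out from the partly racemised 9 and comes back at 9. A kinetic resolution by asymmetric transfer hydrogenation (RhCl(Cp*)[(R,R)-TsDPEN], HCO2H/Et3N, EtOAc, rt) should reduce the 2R ketone preferentially to (2R,4R)-2-(3,4-dimethoxyphenyl)-5,7,8-trimethoxychroman-4-ol F3. The 2S ketone 9 is left behind and is separated from F3 by chromatography. The (R,R)-complex is proposed by analogy with the known facial preference for aryl ketones.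

Step 2. The hindered enolate may be acylated on oxygen (enol carbonate formation), and the amide base may attack the anhydride. The fallback sets out from 3 and comes back at 5. A Claisen condensation under thermodynamic control (NaH, dimethyl carbonate, THF, reflux) should give methyl 3-{2-[(3,4-dimethoxybenzyl)oxy]-3,4,6-trimethoxyphenyl}-3-oxopropanoate F4; only the C-acylated product is stored as its enolate. Ester exchange of F4 with t-BuOH (DMAP cat., toluene, reflux, methanol removed over 4 Å MS) then gives 5.

**Further compounds**

F1 | step 3 | 4,4,4-trifluoro-1-{2-[(3,4-dimethoxybenzyl)oxy]-3,4,6-trimethoxyphenyl}butane-1,3-dione | O=C(CC(=O)C(F)(F)F)c1c(OCc2ccc(OC)c(OC)c2)c(OC)c(OC)cc1OC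
F2 | step 3 | 2-diazo-1-{2-[(3,4-dimethoxybenzyl)oxy]-3,4,6-trimethoxyphenyl}ethanone | [N-]=[N+]=CC(=O)c1c(OCc2ccc(OC)c(OC)c2)c(OC)c(OC)cc1OC
F3 | step 4 | (2R,4R)-2-(3,4-dimethoxyphenyl)-5,7,8-trimethoxychroman-4-ol | COc1ccc([C@H]2C[C@@H](O)c3c(OC)cc(OC)c(OC)c3O2)cc1OC
F4 | step 2 | methyl 3-{2-[(3,4-dimethoxybenzyl)oxy]-3,4,6-trimethoxyphenyl}-3-oxopropanoate | COC(=O)CC(=O)c1c(OCc2ccc(OC)c(OC)c2)c(OC)c(OC)cc1OC
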